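**Plan**

- Retrosynthesis: open the two pyran C–O bonds (O4 of quinolone A to CMe2, O4 of quinolone B to C3), then cut C1–C6 and C4–C5 of the central cyclohexene, then trace both halves back to one 3-formyl-4-oxygenated 7,8-dimethoxy-1-methyl-2-quinolone.
- Enabling feature: the carbocycle is numbered C1 (sp2, on quinolone A), C2 (=CH), C3 (C–Me, C–O), C4 (CH2), C5 (CH on quinolone B), C6 (CH on CMe2O). C5 and C6 are adjacent trans CH centres and the C3 methyl is para to C6, which is the retron of a 1-aryl-1-silyloxy-3-methylbutadiene adding to a β-aryl acrylimide.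
- Forward: quinolone ring (steps 1–3), aldehyde 9 as the branch point (step 4), diene 13 (steps 5–7), dienophile 18 (steps 8–9), cyclohexene by [4+2] union (step 10), C6 carbinol (steps 11–12), then pyran B and pyran A in one acid step (step 13).
- Stereochemistry: C5 and C6 come from the E alkene and the (S,S)-bis(oxazoline) complex of divalent copper; C3 is relayed from C5 through the bridging tether; C1 is transient.

Key step: step 10

Notation: Q = 7,8-dimethoxy-4-(methoxymethoxy)-1-methyl-2-oxo-1,2-dihydroquinolin-3-yl; QH = the 4-hydroxy analogue; C1–C6 as defined above.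

Assumption: diene 13 is drawn as its 1Z isomer and cycloadduct 19 as its 1S epimer (aryl on C1 cis to the imide); neither choice affects the target, because C1 becomes sp2 in step 13.

**Route**

Step 1
Reactants: 1 2,3-dimethoxyaniline
Product: 3 2,3-dimethoxy-N-methylaniline, via N-methoxymethyl aniline 2 (not isolated)
Conditions: (CH2O)n, NaOCH3, MeOH, 65 °C; then NaBH4, 65 °C
Reagents that add atoms: paraformaldehyde (formaldehyde), C=O
Why: Condensation with formaldehyde in methanolic NaOCH3 gives the N,O-acetal, which NaBH4 reduces through the iminium ion, a standard one-pot reductive mono-N-methylation that avoids dialkylation.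

Step 2
Reactants: 3 2,3-dimethoxy-N-methylaniline; 4 diethyl malonate
Product: 6 4-hydroxy-7,8-dimethoxy-1-methylquinolin-2(1H)-one, via malonamate ester 5 (not isolated)
Conditions: Ph2O, 250 °C, ethanol distilled off
Reagents that add atoms: none
Why: Thermal aminolysis of one ester and intramolecular acylation through the acylketene at the only free ortho position, which is para to a methoxy group, is the classical malonate cyclocondensation to 4-hydroxy-2-quinolones.

Step 3
Reactants: 6 4-hydroxy-7,8-dimethoxy-1-methylquinolin-2(1H)-one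
Product: 7 7,8-dimethoxy-4-(methoxymethoxy)-1-methylquinolin-2(1H)-one
Conditions: CH3OCH2Cl, i-Pr2NEt, DMF, 0 °C → rt
Reagents that add atoms: chloromethyl methyl ether, COCCl
Why: The acidic vinylogous carbamic acid is O-alkylated at O4 by the hard chloromethyl ether (Williamson-type acetal formation), giving an acid-labile ether that also directs metalation to C3.

Step 4
Reactants: 7 7,8-dimethoxy-4-(methoxymethoxy)-1-methylquinolin-2(1H)-one
Product: 9 7,8-dimethoxy-4-(methoxymethoxy)-1-methyl-2-oxo-1,2-dihydroquinoline-3-carbaldehyde, via 3-lithioquinolone 8 (not isolated)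
Conditions: n-BuLi, THF, −78 °C; then DMF, −78 → 0 °C; H2O
Reagents that add atoms: N,N-dimethylformamide, CN(C)C=O
Why: Directed ortho-metalation removes the C3–H flanked by the lactam carbonyl and the acetal oxygen, and formylation of the aryllithium with DMF gives the aldehyde when the aminoalkoxide collapses on aqueous work-up; this single aldehyde serves both halves of the molecule.

Step 5
Reactants: 9 7,8-dimethoxy-4-(methoxymethoxy)-1-methyl-2-oxo-1,2-dihydroquinoline-3-carbaldehyde; 10 2-methylprop-1-enylmagnesium bromide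
Product: 11 racemic 3-(1-hydroxy-3-methylbut-2-en-1-yl)-7,8-dimethoxy-4-(methoxymethoxy)-1-methylquinolin-2(1H)-one
Conditions: 10 (THF solution), THF, −78 → 0 °C; aq NH4Cl
Reagents that add atoms: none
Why: Grignard 1,2-addition of the alkenylmagnesium bromide to the aldehyde is fast at low temperature and should outrun addition–elimination at C4; the carbinol centre is racemic and is removed in step 6.

Step 6
Reactants: 11 racemic allylic alcohol
Product: 12 7,8-dimethoxy-4-(methoxymethoxy)-1-methyl-3-(3-methylbut-2-enoyl)quinolin-2(1H)-one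
Conditions: MnO2, CH2Cl2, rt
Reagents that add atoms: none
Why: MnO2 oxidises the doubly activated (allylic and aryl-substituted) secondary alcohol to the enone under neutral conditions that leave the acetal intact.

Step 7
Reactants: 12 enone
Product: 13 3-[(1Z)-1-(tert-butyldimethylsilyloxy)-3-methylbuta-1,3-dien-1-yl]-7,8-dimethoxy-4-(methoxymethoxy)-1-methylquinolin-2(1H)-one
Conditions: t-BuMe2SiOSO2CF3, Et3N, CH2Cl2, −78 → 0 °C
Reagents that add atoms: tert-butyldimethylsilyl trifluoromethanesulfonate, CC(C)(C)[Si](C)(C)OS(=O)(=O)C(F)(F)F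
Why: Soft enolisation (O-silylation of the enone, then γ-deprotonation of a methyl group by Et3N) gives the vinylogous silyl dienol ether, and the preferred s-cis enone conformer should lead to the 1Z isomer.

Step 8
Reactants: 14 oxazolidin-2-one; 15 diethylphosphonoacetic acid
Product: 17 diethyl [2-oxo-2-(2-oxooxazolidin-3-yl)ethyl]phosphonate, via mixed pivalic anhydride 16 (not isolated)
Conditions: (CH3)3CCOCl, Et3N, THF, −20 °C; then LiCl, 14, rt
Reagents that add atoms: none
Why: N-Acylation of the oxazolidinone by the mixed pivalic anhydride, with LiCl activating the weakly nucleophilic carbamate, is the standard one-pot imide synthesis from a carboxylic acid.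

Step 9
Reactants: 9 aldehyde; 17 phosphonate
Product: 18 3-[(E)-3-Q-acryloyl]oxazolidin-2-one
Conditions: LiCl, i-Pr2NEt, CH3CN, rt
Reagents that add atoms: none
Why: Horner–Wadsworth–Emmons olefination under Masamune–Roush conditions gives the E acrylimide because the stabilised phosphonate anion adds reversibly and the mild amine base spares the vinylogous ester.

Step 10
Reactants: 13 silyl dienol ether of quinolone A; 18 acryloyl oxazolidinone of quinolone B
Product: 19 3-{[(1S,5R,6S)-1-(tert-butyldimethylsilyloxy)-3-methyl-1,5-di-Q-cyclohex-2-en-6-yl]carbonyl}oxazolidin-2-one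
Conditions: Cu(OSO2CF3)2 (10 mol %), (S,S)-t-Bu-box [2,2'-(propane-2,2-diyl)bis((4S)-4-tert-butyl-4,5-dihydrooxazole)] (11 mol %), 4 Å molecular sieves, CH2Cl2, −20 °C → rt
Reagents that add atoms: none
Why: The imide binds divalent copper through both carbonyl oxygens in a distorted square-planar complex with the enoyl unit s-cis, and the C4 methylene terminus of the silyl dienol ether (its HOMO coefficient raised by the C1 silyloxy group and the C3 methyl) bonds to C5 while C6 bonds to C1, either in one asynchronous [4+2] event or as a Mukaiyama–Michael addition followed by aldol-type closure of the copper enolate on the silyloxocarbenium ion. The closest known reaction type is the bis(oxazoline)–Cu(OSO2CF3)2 catalysed Diels–Alder and Mukaiyama–Michael chemistry of β-substituted acryloyl oxazolidinones with silyloxy dienes and silyl enol ethers. The cyclohexene closes by intermolecular [4+2] cycloaddition, which in the stepwise limit is a 6-(enolexo)-exo-trig aldol closure. C5 and C6 are set together: their trans relationship follows from suprafacial addition across the E alkene (or, stepwise, from chair closure with quinolone B and the imide equatorial), and their absolute sense 5R,6S follows from the (S,S) ligand, whose tert-butyl group covers the si face of C6 so that the diene adds to the re face. C1 is formed without any control that matters, since it becomes sp2 in step 13. The step needs ortho/para regioselectivity (secured by the polarised diene), trans diastereoselectivity (secured by the alkene geometry) and enantiofacial selectivity (secured by two-point binding of the imide in the chiral copper complex).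

Step 11
Reactants: 19 cycloadduct
Product: 20 methyl (1S,5R,6S)-1-(tert-butyldimethylsilyloxy)-3-methyl-1,5-di-Q-cyclohex-2-ene-6-carboxylate
Conditions: CH3MgBr added to MeOH/CH2Cl2 at 0 °C (forms CH3OMgBr); then 19, 0 °C; aq NH4Cl
Reagents that add atoms: methanol (delivered as CH3OMgBr), CO
Why: Bromomagnesium methoxide chelates the two imide carbonyls and delivers methoxide to the exocyclic one (Evans transesterification), releasing the oxazolidinone at 0 °C without disturbing C6–H or the silyl ether.

Step 12
Reactants: 20 methyl ester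
Product: 21 2-[(1S,5R,6R)-1-(tert-butyldimethylsilyloxy)-3-methyl-1,5-di-Q-cyclohex-2-en-6-yl]propan-2-ol
Conditions: CH3MgBr (excess), THF, 0 °C → rt; aq NH4Cl
Reagents that add atoms: methylmagnesium bromide, C[Mg]Br
Why: Double Grignard addition of the small, weakly basic methyl nucleophile converts the ester into the tertiary carbinol, while the lactam carbonyls are vinylogous carbamates and should not react at this temperature (the C6 descriptor changes by priority only).

Step 13
Reactants: 21 tertiary carbinol
Product: 24 CNP0237003.1 (target), via bis-hydroxyquinolone carbinol 22 (not isolated), via bridged pyran carbinol 23 (not isolated)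
Conditions: CF3CO2H, CH2Cl2, H2O (a few equiv), 0 °C → rt
Reagents that add atoms: none
Why: Acid hydrolyses both MOM acetals and ionises the tertiary allylic C1–OSi bond to a cation stabilised as an extended ortho-quinone methide of quinolone A, which the 4-hydroxyl of quinolone B, held on the same face by C5, captures at C3 (SN1′ etherification closing the bridging pyran B and fixing C3 as S), after which the carbinol ionises and is trapped by the 4-hydroxyl of quinolone A (SN1 cyclodehydration to the 2,2-dimethylpyran A) while C5 and C6 stay untouched.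

**Compound list**

1 | 2,3-dimethoxyaniline | COc1cccc(N)c1OC | starting material
2 | N-(methoxymethyl)-2,3-dimethoxyaniline (not isolated) | COCNc1cccc(OC)c1OC | intermediate
3 | 2,3-dimethoxy-N-methylaniline | CNc1cccc(OC)c1OC | intermediate
4 | diethyl malonate | CCOC(=O)CC(=O)OCC | starting material
5 | ethyl 3-[(2,3-dimethoxyphenyl)(methyl)amino]-3-oxopropanoate (not isolated) | CCOC(=O)CC(=O)N(C)c1cccc(OC)c1OC | intermediate
6 | 4-hydroxy-7,8-dimethoxy-1-methylquinolin-2(1H)-one | COc1ccc2c(O)cc(=O)n(C)c2c1OC | intermediate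
7 | 7,8-dimethoxy-4-(methoxymethoxy)-1-methylquinolin-2(1H)-one | COc1ccc2c(OCOC)cc(=O)n(C)c2c1OC | intermediate
8 | 3-lithio-7,8-dimethoxy-4-(methoxymethoxy)-1-methylquinolin-2(1H)-one (not isolated) | COc1ccc2c(OCOC)c([Li])c(=O)n(C)c2c1OC | intermediate
9 | 7,8-dimethoxy-4-(methoxymethoxy)-1-methyl-2-oxo-1,2-dihydroquinoline-3-carbaldehyde | COc1ccc2c(OCOC)c(C=O)c(=O)n(C)c2c1OC | intermediate
10 | 2-methylprop-1-enylmagnesium bromide | CC(C)=C[Mg]Br | starting material
11 | racemic 3-(1-hydroxy-3-methylbut-2-en-1-yl)-7,8-dimethoxy-4-(methoxymethoxy)-1-methylquinolin-2(1H)-one | COc1ccc2c(OCOC)c(C(O)C=C(C)C)c(=O)n(C)c2c1OC | intermediate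
12 | 7,8-dimethoxy-4-(methoxymethoxy)-1-methyl-3-(3-methylbut-2-enoyl)quinolin-2(1H)-one | COc1ccc2c(OCOC)c(C(=O)C=C(C)C)c(=O)n(C)c2c1OC | intermediate
13 | 3-[(1Z)-1-(tert-butyldimethylsilyloxy)-3-methylbuta-1,3-dien-1-yl]-7,8-dimethoxy-4-(methoxymethoxy)-1-methylquinolin-2(1H)-one | COc1ccc2c(OCOC)c(c(=O)n(C)c2c1OC)/C(O[Si](C)(C)C(C)(C)C)=C/C(C)=C | intermediate
14 | oxazolidin-2-one | O=C1NCCO1 | starting material
15 | diethylphosphonoacetic acid | CCOP(=O)(CC(=O)O)OCC | starting material
16 | diethylphosphonoacetic pivalic anhydride (not isolated) | CCOP(=O)(CC(=O)OC(=O)C(C)(C)C)OCC | intermediate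
17 | diethyl [2-oxo-2-(2-oxooxazolidin-3-yl)ethyl]phosphonate | CCOP(=O)(CC(=O)N1CCOC1=O)OCC | intermediate
18 | 3-[(E)-3-Q-acryloyl]oxazolidin-2-one | O=C1OCCN1C(=O)/C=C/c1c(OCOC)c2ccc(OC)c(OC)c2n(C)c1=O | intermediate
19 | 3-{[(1S,5R,6S)-1-(tert-butyldimethylsilyloxy)-3-methyl-1,5-di-Q-cyclohex-2-en-6-yl]carbonyl}oxazolidin-2-one | COc1ccc2c(OCOC)c(c(=O)n(C)c2c1OC)[C@]1(O[Si](C)(C)C(C)(C)C)C=C(C)C[C@@H](c3c(OCOC)c4ccc(OC)c(OC)c4n(C)c3=O)[C@@H]1C(=O)N5CCOC5=O | intermediate
20 | methyl (1S,5R,6S)-1-(tert-butyldimethylsilyloxy)-3-methyl-1,5-di-Q-cyclohex-2-ene-6-carboxylate | COc1ccc2c(OCOC)c(c(=O)n(C)c2c1OC)[C@]1(O[Si](C)(C)C(C)(C)C)C=C(C)C[C@@H](c3c(OCOC)c4ccc(OC)c(OC)c4n(C)c3=O)[C@@H]1C(=O)OC | intermediate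
21 | 2-[(1S,5R,6R)-1-(tert-butyldimethylsilyloxy)-3-methyl-1,5-di-Q-cyclohex-2-en-6-yl]propan-2-ol | COc1ccc2c(OCOC)c(c(=O)n(C)c2c1OC)[C@]1(O[Si](C)(C)C(C)(C)C)C=C(C)C[C@@H](c3c(OCOC)c4ccc(OC)c(OC)c4n(C)c3=O)[C@@H]1C(C)(C)O | intermediate
22 | 2-[(1S,5R,6R)-1-(tert-butyldimethylsilyloxy)-3-methyl-1,5-di-QH-cyclohex-2-en-6-yl]propan-2-ol (not isolated) | COc1ccc2c(O)c(c(=O)n(C)c2c1OC)[C@]1(O[Si](C)(C)C(C)(C)C)C=C(C)C[C@@H](c3c(O)c4ccc(OC)c(OC)c4n(C)c3=O)[C@@H]1C(C)(C)O | intermediate
23 | (3S,5R,6S) bridged pyran B compound with C1=C2, free 4-hydroxyl on quinolone A and the C6 propan-2-ol (not isolated) | COc1ccc2c(O)c(c(=O)n(C)c2c1OC)C1=C[C@]2(C)C[C@@H](c4c(c5ccc(OC)c(OC)c5n(C)c4=O)O2)[C@@H]1C(C)(C)O | intermediate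
24 | CNP0237003.1, (3S,5R,6S) bis-pyrano dimer (route numbering) | COc1ccc2c3c(c(=O)n(C)c2c1OC)C1=C[C@]2(C)C[C@@H](c4c(c5ccc(OC)c(OC)c5n(C)c4=O)O2)[C@@H]1C(C)(C)O3 | target

**Count and risks**

Total step count: 13. Longest linear sequence: 11 steps (steps 1, 2, 3, 4, 5, 6, 7, 10, 11, 12, 13).

Step 10. The lactam carbonyls of either partner may sequester the copper catalyst. Addition to the electron-rich β-aryl acrylimide may be slow enough that protodesilylation of the diene wins. The reaction may stop at the open-chain Michael adduct, or the facial selectivity may be poor. The fallback replaces catalyst control by a covalent auxiliary. It sets out from aldehyde 9. Commercial (R)-4-benzyloxazolidin-2-one is acylated with acid 15 through anhydride 16, as in step 8, to give diethyl {2-[(4R)-4-benzyl-2-oxooxazolidin-3-yl]-2-oxoethyl}phosphonate F1. Olefination of 9 with F1 (LiCl, i-Pr2NEt, CH3CN) gives (4R)-4-benzyl-3-[(E)-3-Q-acryloyl]oxazolidin-2-one F2. Reaction of F2 with diene 13 under (C2H5)2AlCl (excess, CH2Cl2, −78 → −20 °C) passes through the chelated aluminium imide, in which the benzyl group shields the si face of C6, and should give the auxiliary-bearing cycloadduct F3. Methanolysis of F3 with CH3OMgBr returns to the route at methyl ester 20.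

Step 13. The carbinol oxygen may capture the C1–C3 allyl cation in a cineole-type bridging, or the cation may lose the C6 proton and erode that centre, before the two phenolic oxygens close their rings. The fallback separates the two closures and keeps the carbinol absent during ionisation of C1. It sets out from ester 20. Treatment with CF3CO2H in wet CH2Cl2, then warming, should remove the acetals, close pyran B and acylate O4 of quinolone A with the C6 ester, giving the bridged lactone F4. Excess CH3MgBr (THF, 0 °C) opens this aryl lactone to carbinol 23, where the route is rejoined. A catalytic amount of 4-CH3C6H4SO3H in toluene at 40 °C, too mild to reopen the aryl ether of pyran B, then closes pyran A to 24.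

Step 11. Methoxide may attack the ring carbonyl of the hindered imide and open the oxazolidinone, or base may induce β-elimination of silanolate across C1–C6. The fallback changes nucleophile and intermediate. It sets out from cycloadduct 19. LiOH/H2O2 (THF/H2O, 0 °C), whose hydroperoxide anion attacks the exocyclic carbonyl most selectively, gives the (1S,5R,6S) carboxylic acid F5. Esterification of F5 with (CH3)3SiCHN2 in MeOH/toluene returns to the route at methyl ester 20.

Further compounds
F1 | step 10 | diethyl {2-[(4R)-4-benzyl-2-oxooxazolidin-3-yl]-2-oxoethyl}phosphonate | CCOP(=O)(CC(=O)N1[C@H](Cc2ccccc2)COC1=O)OCC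
F2 | step 10 | (4R)-4-benzyl-3-[(E)-3-Q-acryloyl]oxazolidin-2-one | O=C1OC[C@@H](Cc2ccccc2)N1C(=O)/C=C/c3c(OCOC)c4ccc(OC)c(OC)c4n(C)c3=O
F3 | step 10 | (4R)-4-benzyl-3-{[(1S,5R,6S)-1-(tert-butyldimethylsilyloxy)-3-methyl-1,5-di-Q-cyclohex-2-en-6-yl]carbonyl}oxazolidin-2-one | COc1ccc2c(OCOC)c(c(=O)n(C)c2c1OC)[C@]1(O[Si](C)(C)C(C)(C)C)C=C(C)C[C@@H](c3c(OCOC)c4ccc(OC)c(OC)c4n(C)c3=O)[C@@H]1C(=O)N5[C@H](Cc6ccccc6)COC5=O
F4 | step 13 | (3S,5R,6S) bridged lactone with pyran B closed and O4 of quinolone A acylated by the C6 carboxyl | COc1ccc2c3c(c(=O)n(C)c2c1OC)C1=C[C@]2(C)C[C@@H](c4c(c5ccc(OC)c(OC)c5n(C)c4=O)O2)[C@@H]1C(=O)O3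
F5 | step 11 | (1S,5R,6S)-1-(tert-butyldimethylsilyloxy)-3-methyl-1,5-di-Q-cyclohex-2-ene-6-carboxylic acid | COc1ccc2c(OCOC)c(c(=O)n(C)c2c1OC)[C@]1(O[Si](C)(C)C(C)(C)C)C=C(C)C[C@@H](c3c(OCOC)c4ccc(OC)c(OC)c4n(C)c3=O)[C@@H]1C(=O)O
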